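- Time is the first thing to watch. In Monday's run the isomer falls by 0.115 d⁻¹ of the charge between its first two readings, but by 0.00306 d⁻¹ after 1.04 d, so the rate has dropped by a factor of about 37.6, as far as the scatter lets you read it.
- What slows it? Monday's last reading leaves 50.3% of the charge missing, more than the impurity's 44.1% of the starting material, so I read the impurity as the drain and its running down as the slowing.
- What is asked is the ratio of isomer to target, so over the span of the readings you can try replacing its curve by one number. The summed isomer readings of both runs over the summed target readings come to 6.23; this is the mean ratio.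
- Check the error this makes. The first three readings of both runs give 5.80, the last three 6.76, so the mean errs by about 0.478.
- My commitment for the new flask is the mean ratio, give or take that error, at 1.5 h and 4.0 d. Both are extrapolations, since 1.5 h lies before the first reading at 5 h and 4.0 d after the last at 3.00 d. I offer nothing at 2.0 min, which lies earlier still.

| flask | starting material | protic impurity | catalyst | remark | time |
|---|---|---|---|---|---|
| Thursday's | 0.59 M | 0.17 M | 0.1 mol% | run made earlier |  |
| Monday's | 0.59 M | 0.26 M | 0.1 mol% | run made earlier |  |
| flask | 0.59 M | 0.118 M | 0.1 mol% |  | 4.0 d |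

| run | time / d | isomer of the product / % | target / % |
|---|---|---|---|
| Thursday's | 0.208 | 59.8 | 9.9 |
| Thursday's | 0.625 | 58.2 | 10.0 |
| Thursday's | 1.04 | 57.3 | 10.4 |
| Thursday's | 1.67 | 56.0 | 8.4 |
| Thursday's | 2.50 | 56.5 | 8.5 |
| Thursday's | 3.00 | 56.9 | 7.9 |
| Monday's | 0.208 | 51.4 | 8.8 |
| Monday's | 0.625 | 46.6 | 8.5 |
| Monday's | 1.04 | 44.5 | 7.2 |
| Monday's | 1.67 | 45.0 | 8.0 |
| Monday's | 2.50 | 45.7 | 6.4 |
| Monday's | 3.00 | 43.9 | 5.8 |

(scatter of a reading: 1 percentage point)

- the earlier runs were read with a standard deviation of 1 percentage point

- ratio of isomer of the product to target at 2.0 min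
- ratio of isomer of the product to target at 1.5 h
- ratio of isomer of the product to target at 4.0 d

- The forecast gave 6 at 2.0 min and 6 at 1.5 h, on the ground that the ratio “barely depends on impurity early on”, and 7.5 at 4.0 d from a slow decay of the target.
- The flask gives 0.218, 5.59 and 6.10. The mean ratio stands 0.130 from the last value, but 0.640 from the middle one, beyond its error.

    starting material + protic impurity → quenched substrate (k = 0.0700 M⁻¹ min⁻¹)
    starting material ⇌ target (K = 1.60, k = 0.0220 min⁻¹)
    target + catalyst ⇌ isomer of the product + catalyst, rate k3*[catalyst]*[target] forward; the back reaction follows from the equilibrium constant (K = 6.10, k = 350 M⁻¹ min⁻¹)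

- In this flask the target–isomer step relaxes with a half-life of 0.0481 h at 4.00 d, short against 4.0 d, which is the mark of thermodynamic control at the end. That half-life is longer than 2.0 min, and in this flask isomer passes target at 0.00568 d, after that early time.
- On the neighbour flask with 0.24 M of starting material, the mean ratio gives 6.23 at 4.0 d. The computed ratio there is 6.10, with 48.8% of the charge as quenched substrate.

The runs are calculated for an exercise.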